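## Analysis of the target

Cryptomerin A (19) is a biflavone without any stereocentre. Two 2-aryl-4H-chromen-4-one units are joined by one diaryl ether oxygen, which links C6 of the methoxylated flavone (the acacetin half: 5,7-dihydroxy, 4'-methoxy) to C4' of ring B of the unmethylated flavone (the apigenin half: 5,7-dihydroxy). The only geometric element in the whole route is the double bond of one transient enol ether. The sensitive groups are four phenols (two chelated to the C4 carbonyls), two pyranone rings that hot alkali or hard carbon nucleophiles open at C2, and one aryl methyl ether that must survive the unmasking of the four hydroxyls. Three things make the synthesis hard. The ether oxygen sits on C6 between the oxygenated carbons C5 and C7, so it is hindered and its 6- versus 8-placement must be unambiguous. Five phenolic oxygens must be told apart so that exactly one ends as a methyl ether. Two different flavones must be built without the chemistry of one damaging the other. The strategy rests on ring A of the apigenin half: C5, C7 and C8a carry oxygen, C6 and C8 carry hydrogen, and C4a carries the acyl carbon C4, which is the folding pattern of a polyketide. That ring can therefore be stored as a 4-benzyloxy-2-pyrone (pyrone C2, C3, C4, C5, C6 become C5, C6, C7, C8, C8a; the side-chain methylene becomes C4a), and forming the single bond C4a–C5 turns the lactone into the arene with no atom gained or lost.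

## Retrosynthetic reasoning

19 ⇐ 18. The last operation removes three benzyl ethers. Benzyl is chosen for every oxygen that must end as a hydroxyl because it is cleaved under conditions that leave the methyl ether and the diaryl ether alone. The methyl group is carried from the start inside 5, so no late selective methylation is needed.

18 ⇐ 17. The O1–C2 bond of the pyranone of the unmethylated half is cut, giving the o,o'-dihydroxyaryl 1,3-diketone 17. The forward reaction is an acid cyclodehydration. The aryl ring of 17 is symmetric, so either hydroxyl gives the same flavone and no regiochemical question arises.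

17 ⇐ 15 (key disconnection). The bond C4a–C5 of ring A of the unmethylated half is cut and the ring is written as the 4-benzyloxy-2-pyrone 15, an isomer of 17. The cut is made here because it replaces a protected, differentiated 1,3,5-trioxygenated acetophenone by the cheap pyrone 10 and delivers the ring with exactly one protected and two free hydroxyls. The forward mechanism needs one correction against the simplest picture. The side-chain methylene and the lactone carbonyl are both attached to the C6–O1 unit of the pyrone, so a direct attack would have to form a four-membered ring inside the heterocycle. The lactone must therefore be opened first by an alkoxide, giving the open-chain ester 16, and the same carbon–carbon bond is then made by a Dieckmann-type closure. The alkoxide is chosen to match the benzyl ether, so that exchange at the enol ether carbon cannot alter the protecting group.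

15 ⇐ 14 + 13. The bond between the central methylene of the 1,3-diketone and the carbonyl on the pyrone side is cut, giving the silyl enol ether 14 and the acid chloride 13. A base-mediated crossed Claisen condensation is avoided on purpose. The methylene of 13 is a vinylogous malonate position and far more acidic than the methyl ketone 9, so any amine or metal amide would enolise the acyl donor (ketene formation, self-condensation) instead of the ketone. Pre-forming the nucleophile as 14 and acylating under Lewis acid conditions keeps the medium non-basic. 14 comes from 9 by kinetic enolisation.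

13 ⇐ 12 ⇐ 11 ⇐ 10. The acid chloride is traced to the acid 12, which comes from carboxylation of the vinylogous enolate of 11, and 11 from O-benzylation of 10. Three steps give the whole future ring A of the unmethylated half.

9 ⇐ 7 + 8. The diaryl ether is cut at the bond between oxygen and the para-phenylene ring, giving the phenol 7 and 8. The forward reaction is a nucleophilic aromatic substitution activated by the para-acetyl group. It is placed after the flavone of the methoxylated half is complete, so that only one enolisable ketone is present during that flavone synthesis and the acetyl group of 8 arrives exactly where the diketone chain is to grow.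

7 ⇐ 6 ⇐ 4 + 5. The pyranone of the methoxylated half is opened at O1–C2 to the diketone 6, and 6 is cut between C2 and C3 into the acetophenone 4 and the acid chloride 5. In 6 only the hydroxyl ortho to the acyl group can close the ring, so the other hydroxyl ends unambiguously at C6 between the two benzyl ethers.

4 ⇐ 2 ⇐ 1. The C6 oxygen is introduced by para-hydroxylation (Elbs oxidation) of 2. The position para to the one free hydroxyl of 2 is the carbon between the two benzyloxy groups, which fixes the 6- rather than 8-oxygenation. 2 comes from selective dibenzylation of 1, whose chelated hydroxyl stays free.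

## Alternatives that were turned down

Alternative 1: The para-phenylene ring B of the apigenin half is cut at C3'–C4' and C5'–C6'. In the forward direction methyl coumalate A1 and the aryl ethynyl ether A2 would undergo a [4+2] cycloaddition, and loss of CO2 from the bridged lactone would give the methyl 4-aryloxybenzoate A3.
- For: the hindered C–O bond already exists before the ring forms, so no substitution at a di-ortho-substituted phenoxide is needed. The regiochemistry should be reliably para, because the nucleophilic terminal alkyne carbon bonds to C6 of A1. On the ether bond this alternative is stronger than the chosen route.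
- Against: the ring it builds is a plain para-disubstituted benzene, which 8 supplies for nothing. A2 is an ynol ether of a tetraoxygenated phenol that needs its own multistep preparation and is prone to hydration and ketene chemistry. After A3 neither flavone exists: the ring A acylation, both pyranones and the conversion of the ester into the diketone all remain, so the longest sequence would be clearly longer.
- In its place the chosen route accepts one substitution at a hindered phenoxide (step 5) and spends its ring construction on ring A, where the differentiated trioxygenation is the expensive feature.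

Alternative 2: Ring A of the acacetin half is cut at C7–C8 and C4a–C5. In the forward direction the silyl dienol ether of the pyranone A4 would act as a 1,3-dinucleophile (methyl carbon and ring C5) towards the aryloxymalonyl dichloride A5 and give A6, which is one hydrogenolysis away from 19.
- For: it is the most convergent plan. The ether oxygen is introduced on an unhindered malonate carbon, the acacetin half needs no protecting group, and on step count it clearly beats the chosen route.
- Against: it depends on double C-acylation. Malonyl dichlorides usually react with enol derivatives through chlorocarbonyl ketenes by C,O-acylation to 4-hydroxy-2-pyranones, and here the pyranone oxygen is well placed to give a fused pyrone instead of a benzene ring. A5 must be made from a complete flavone and is itself prone to ketene formation, so a failure is paid for at the most advanced stage with both halves consumed.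
- The chosen route closes its ring intramolecularly, by a known reaction type, on a chain for which the arene is the favoured six-membered C–C closure, and pays for that with more steps.

Alternative 3: Both pyranones are cut at C2–C3. In the forward direction the bis-ester A7 would undergo two Baker–Venkataraman acyl transfers with excess base and give the open bis(1,3-diketone) A8, and acid would then close both pyranones.
- For: every operation is classical flavone chemistry and two C–C bonds form in one operation. On the reliability of the individual reactions this alternative is stronger than the chosen route.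
- Against: its key step closes no ring, so all oxygenation of both A rings must be carried in as protected acetophenones. A7 needs two different esters placed in order on a hydroquinone-type acetophenone that already carries the diaryl ether. Two enolates and two esters coexist in the rearrangement, which allows intermolecular acyl transfer and ester cleavage, and four benzyl groups must be removed at the end.
- The chosen route offers a shorter, less protected apigenin side: ring A comes from 10 in three steps with a single protecting group. What it gives up is the certainty of a textbook acyl transfer.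

Key step: step 11

Remark: 1,3-diketones are drawn and named in the diketo form although they exist largely as chelated enols; this changes no connectivity.

## Route

Step 1
Reactants: 1 2',4',6'-trihydroxyacetophenone
Product: 2 1-[2,4-bis(benzyloxy)-6-hydroxyphenyl]ethanone
Conditions: BnBr (2.1 equiv), K2CO3, DMF, 25 °C
Reagents that add atoms: benzyl bromide, BrCc1ccccc1
Why: Williamson etherification of the two more acidic and accessible phenols; the third hydroxyl is held in a hydrogen bond to the acetyl carbonyl and stays free, and it is the hydroxyl later needed as the pyranone oxygen.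

Step 2
Reactants: 2 1-[2,4-bis(benzyloxy)-6-hydroxyphenyl]ethanone
Product: 4 1-[2,4-bis(benzyloxy)-3,6-dihydroxyphenyl]ethanone, via potassium aryl sulfate 3 (not isolated)
Conditions: K2S2O8, aq. KOH, pyridine, 15 °C; then aq. HCl, Na2SO3, 70 °C
Reagents that add atoms: potassium peroxodisulfate, [K+].[K+].[O-]S(=O)(=O)OOS(=O)(=O)[O-]
Why: Elbs persulfate oxidation: the phenoxide attacks a peroxide oxygen through its para carbon, which is the carbon between the two benzyloxy groups and becomes C6 of the flavone. Dilute acid then hydrolyses the aryl sulfate 3 at the S–O bond and should leave the benzyl ethers intact.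

Step 3
Reactants: 4 1-[2,4-bis(benzyloxy)-3,6-dihydroxyphenyl]ethanone; 5 4-methoxybenzoyl chloride
Product: 6 1-[2,4-bis(benzyloxy)-3,6-dihydroxyphenyl]-3-(4-methoxyphenyl)propane-1,3-dione
Conditions: LiN(SiMe3)2 (4.2 equiv), THF, −78 to −10 °C; then 5, −78 °C to rt; aq. HCl work-up
Reagents that add atoms: none
Why: C-aroylation of a ketone enolate in the presence of lithium phenoxides (polyanion acylation): the enolate carbon of the trilithium salt is the most nucleophilic site, while one phenoxide is chelated and the other is flanked by two benzyloxy groups. The extra equivalent of base takes up the acidic proton of the diketone as it forms.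

Step 4
Reactants: 6 1-[2,4-bis(benzyloxy)-3,6-dihydroxyphenyl]-3-(4-methoxyphenyl)propane-1,3-dione
Product: 7 5,7-bis(benzyloxy)-6-hydroxy-2-(4-methoxyphenyl)-4H-chromen-4-one
Conditions: TsOH·H2O (cat.), toluene, 80 °C
Reagents that add atoms: none
Why: Acid-catalysed cyclodehydration of an o-hydroxyaryl 1,3-diketone to a flavone: only the hydroxyl ortho to the acyl group can reach the distal carbonyl, so the second hydroxyl ends as the free 6-OH. The mild sulfonic acid should spare the benzyl ethers.

Step 5
Reactants: 7 5,7-bis(benzyloxy)-6-hydroxy-2-(4-methoxyphenyl)-4H-chromen-4-one; 8 4'-fluoroacetophenone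
Product: 9 6-(4-acetylphenoxy)-5,7-bis(benzyloxy)-2-(4-methoxyphenyl)-4H-chromen-4-one
Conditions: K2CO3, DMSO, 120 °C (8 in excess)
Reagents that add atoms: none
Why: Nucleophilic aromatic substitution by addition–elimination: the para-acetyl group stabilises the Meisenheimer adduct and fluoride leaves. The flavone has no acidic C–H and tolerates anhydrous carbonate, and the excess of 8 covers its loss by self-condensation.

Step 6
Reactants: 10 4-hydroxy-6-methyl-2H-pyran-2-one
Product: 11 4-(benzyloxy)-6-methyl-2H-pyran-2-one
Conditions: PhCH2OH, PPh3, DIAD, THF, 0 °C to rt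
Reagents that add atoms: benzyl alcohol, OCc1ccccc1
Why: Mitsunobu etherification: the vinylogous acid 10 protonates the betaine and the pyronate attacks the alkoxyphosphonium ion through oxygen, which avoids the C3-benzylation that benzyl halides and base can cause.

Step 7
Reactants: 11 4-(benzyloxy)-6-methyl-2H-pyran-2-one
Product: 12 2-[4-(benzyloxy)-2-oxo-2H-pyran-6-yl]acetic acid
Conditions: LiN(SiMe3)2, THF, −78 °C; CO2; then cold aq. HCl
Reagents that add atoms: carbon dioxide, O=C=O
Why: Carboxylation of a stabilised carbanion: the amide base gives the vinylogous enolate at the 6-methyl group, conjugated through the ring to the lactone carbonyl, and CO2 traps it at carbon. Cold acidification avoids decarboxylation of the vinylogous malonic acid.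

Step 8
Reactants: 12 2-[4-(benzyloxy)-2-oxo-2H-pyran-6-yl]acetic acid
Product: 13 2-[4-(benzyloxy)-2-oxo-2H-pyran-6-yl]acetyl chloride
Conditions: (COCl)2, DMF (cat.), CH2Cl2, 0 °C to rt; evaporate, use crude
Reagents that add atoms: oxalyl chloride, O=C(Cl)C(=O)Cl
Why: Acid chloride formation through the chloroiminium (Vilsmeier-type) intermediate; no base is present, so the acidic methylene is not deprotonated and no ketene forms.

Step 9
Reactants: 9 6-(4-acetylphenoxy)-5,7-bis(benzyloxy)-2-(4-methoxyphenyl)-4H-chromen-4-one
Product: 14 5,7-bis(benzyloxy)-2-(4-methoxyphenyl)-6-{4-[1-(trimethylsilyloxy)ethenyl]phenoxy}-4H-chromen-4-one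
Conditions: LiN(SiMe3)2, Me3SiCl, THF, −78 °C; non-aqueous work-up, use crude
Reagents that add atoms: chlorotrimethylsilane, C[Si](C)(C)Cl
Why: Kinetic enolisation of the only enolisable ketone and O-silylation to the silyl enol ether; the vinylic C3–H of the flavone and the benzylic ether positions are not deprotonated at this temperature.

Step 10
Reactants: 14 5,7-bis(benzyloxy)-2-(4-methoxyphenyl)-6-{4-[1-(trimethylsilyloxy)ethenyl]phenoxy}-4H-chromen-4-one; 13 2-[4-(benzyloxy)-2-oxo-2H-pyran-6-yl]acetyl chloride
Product: 15 5,7-bis(benzyloxy)-6-(4-{4-[4-(benzyloxy)-2-oxo-2H-pyran-6-yl]-3-oxobutanoyl}phenoxy)-2-(4-methoxyphenyl)-4H-chromen-4-one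
Conditions: ZnCl2 (1.0 M in Et2O, 1.2 equiv), CH2Cl2, 0 °C to rt
Reagents that add atoms: none
Why: Lewis acid promoted C-acylation of a silyl enol ether by an acid chloride (Mukaiyama-type acylation) to the 1,3-diketone. No base is present, so the methylene of 13, far more acidic than a methyl ketone, is never deprotonated and neither ketene formation nor self-condensation of the acyl donor should compete. The silyl enol ether is the strongest π-nucleophile in either partner.

Step 11
Reactants: 15 5,7-bis(benzyloxy)-6-(4-{4-[4-(benzyloxy)-2-oxo-2H-pyran-6-yl]-3-oxobutanoyl}phenoxy)-2-(4-methoxyphenyl)-4H-chromen-4-one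
Product: 17 1-[4-(benzyloxy)-2,6-dihydroxyphenyl]-3-(4-{[5,7-bis(benzyloxy)-2-(4-methoxyphenyl)-4-oxo-4H-chromen-6-yl]oxy}phenyl)propane-1,3-dione, via open-chain benzyl ester 16 (not isolated)
Conditions: Mg(OCH2Ph)2 (from Mg(n-Bu)2 and PhCH2OH), THF, 0 to 50 °C; then aq. HCl
Reagents that add atoms: none
Why: The reaction is the magnesium alkoxide ring transformation of a 6-(2-oxoalkyl)-2-pyrone into an acylated 1,3,5-trioxygenated benzene, a lactone-to-arene isomerisation of the Claisen (Dieckmann) type. The 1,3-diketone is first bound as its magnesium enolate; direct attack of the pyrone-bound methylene on the lactone carbonyl is geometrically excluded, because both carbons hang on the same C6–O1 unit and would have to form a four-membered ring inside the pyrone, so benzyloxide first adds to the lactone carbonyl and opens it to the benzyl ester 16. The former ring double bond survives in 16 as the E enol ether, which holds the ester carbon C1 and the new C5 ketone on the same side (numbering of the nonenoate chain). The methylene C6 between the C5 and C7 carbonyls of the magnesium triketonate then attacks the ester carbonyl in a 6-exo-trig closure, benzyloxide is expelled, and enolisation gives the aromatic ring, which makes the sequence irreversible and forms the bond that becomes C4a–C5 of the apigenin half. No stereocentre is formed. Two selectivities are needed: the Claisen closure must beat aldol closures, and the benzyl ether must stay in place. The first is secured because the enol ether leaves C2 of 16 as a non-enolisable vinylic carbon (no attack on C7) and the aryl ketone C9 lies in the magnesium chelate as an electron-rich enolate (no attack by C4); the second because the alkoxide is benzyloxide, so any addition–elimination at the benzyloxy-bearing carbon returns the same ether. The new ring is symmetric, so its two hydroxyls are equivalent for step 12.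

Step 12
Reactants: 17 1-[4-(benzyloxy)-2,6-dihydroxyphenyl]-3-(4-{[5,7-bis(benzyloxy)-2-(4-methoxyphenyl)-4-oxo-4H-chromen-6-yl]oxy}phenyl)propane-1,3-dione
Product: 18 5,7-bis(benzyloxy)-6-{4-[7-(benzyloxy)-5-hydroxy-4-oxo-4H-chromen-2-yl]phenoxy}-2-(4-methoxyphenyl)-4H-chromen-4-one
Conditions: TsOH·H2O (cat.), toluene, 80 °C
Reagents that add atoms: none
Why: Acid-catalysed cyclodehydration of the o-hydroxyaryl 1,3-diketone to the second flavone; either of the two equivalent hydroxyls adds to the distal carbonyl and the other remains as the chelated 5-OH.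

Step 13
Reactants: 18 5,7-bis(benzyloxy)-6-{4-[7-(benzyloxy)-5-hydroxy-4-oxo-4H-chromen-2-yl]phenoxy}-2-(4-methoxyphenyl)-4H-chromen-4-one
Product: 19 cryptomerin A, 5,7-dihydroxy-6-[4-(5,7-dihydroxy-4-oxo-4H-chromen-2-yl)phenoxy]-2-(4-methoxyphenyl)-4H-chromen-4-one
Conditions: H2 (1 atm), Pd/C (10% palladium on carbon), THF/MeOH, rt
Reagents that add atoms: none
Why: Hydrogenolysis of three benzyl aryl ethers; the aryl methyl ether and the diaryl ether are inert, and the conjugated C2=C3 bonds of the flavones are reduced only slowly, so the reaction is stopped after uptake of three equivalents of hydrogen.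

## Compound list

1 | 2',4',6'-trihydroxyacetophenone | CC(=O)c1c(O)cc(O)cc1O | starting material
2 | 1-[2,4-bis(benzyloxy)-6-hydroxyphenyl]ethanone | CC(=O)c1c(O)cc(OCc2ccccc2)cc1OCc1ccccc1 | intermediate
3 | potassium 3-acetyl-2,6-bis(benzyloxy)-4-hydroxyphenyl sulfate | CC(=O)c1c(O)cc(OCc2ccccc2)c(OS(=O)(=O)[O-])c1OCc1ccccc1.[K+] | intermediate
4 | 1-[2,4-bis(benzyloxy)-3,6-dihydroxyphenyl]ethanone | CC(=O)c1c(O)cc(OCc2ccccc2)c(O)c1OCc1ccccc1 | intermediate
5 | 4-methoxybenzoyl chloride | COc1ccc(C(Cl)=O)cc1 | starting material
6 | 1-[2,4-bis(benzyloxy)-3,6-dihydroxyphenyl]-3-(4-methoxyphenyl)propane-1,3-dione | COc1ccc(C(=O)CC(=O)c2c(O)cc(OCc3ccccc3)c(O)c2OCc2ccccc2)cc1 | intermediate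
7 | 5,7-bis(benzyloxy)-6-hydroxy-2-(4-methoxyphenyl)-4H-chromen-4-one | COc1ccc(-c2cc(=O)c3c(OCc4ccccc4)c(O)c(OCc4ccccc4)cc3o2)cc1 | intermediate
8 | 4'-fluoroacetophenone | CC(=O)c1ccc(F)cc1 | starting material
9 | 6-(4-acetylphenoxy)-5,7-bis(benzyloxy)-2-(4-methoxyphenyl)-4H-chromen-4-one | COc1ccc(-c2cc(=O)c3c(OCc4ccccc4)c(Oc4ccc(C(C)=O)cc4)c(OCc4ccccc4)cc3o2)cc1 | intermediate
10 | 4-hydroxy-6-methyl-2H-pyran-2-one | Cc1cc(O)cc(=O)o1 | starting material
11 | 4-(benzyloxy)-6-methyl-2H-pyran-2-one | Cc1cc(OCc2ccccc2)cc(=O)o1 | intermediate
12 | 2-[4-(benzyloxy)-2-oxo-2H-pyran-6-yl]acetic acid | OC(=O)Cc1cc(OCc2ccccc2)cc(=O)o1 | intermediate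
13 | 2-[4-(benzyloxy)-2-oxo-2H-pyran-6-yl]acetyl chloride | ClC(=O)Cc1cc(OCc2ccccc2)cc(=O)o1 | intermediate
14 | 5,7-bis(benzyloxy)-2-(4-methoxyphenyl)-6-{4-[1-(trimethylsilyloxy)ethenyl]phenoxy}-4H-chromen-4-one | COc1ccc(-c2cc(=O)c3c(OCc4ccccc4)c(Oc4ccc(C(=C)O[Si](C)(C)C)cc4)c(OCc4ccccc4)cc3o2)cc1 | intermediate
15 | 5,7-bis(benzyloxy)-6-(4-{4-[4-(benzyloxy)-2-oxo-2H-pyran-6-yl]-3-oxobutanoyl}phenoxy)-2-(4-methoxyphenyl)-4H-chromen-4-one | COc1ccc(-c2cc(=O)c3c(OCc4ccccc4)c(Oc4ccc(C(=O)CC(=O)Cc5cc(OCc6ccccc6)cc(=O)o5)cc4)c(OCc4ccccc4)cc3o2)cc1 | intermediate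
16 | benzyl (2E)-3-(benzyloxy)-9-(4-{[5,7-bis(benzyloxy)-2-(4-methoxyphenyl)-4-oxo-4H-chromen-6-yl]oxy}phenyl)-5,7,9-trioxonon-2-enoate | COc1ccc(-c2cc(=O)c3c(OCc4ccccc4)c(Oc4ccc(C(=O)CC(=O)CC(=O)C/C(OCc5ccccc5)=C\C(=O)OCc5ccccc5)cc4)c(OCc4ccccc4)cc3o2)cc1 | intermediate
17 | 1-[4-(benzyloxy)-2,6-dihydroxyphenyl]-3-(4-{[5,7-bis(benzyloxy)-2-(4-methoxyphenyl)-4-oxo-4H-chromen-6-yl]oxy}phenyl)propane-1,3-dione | COc1ccc(-c2cc(=O)c3c(OCc4ccccc4)c(Oc4ccc(C(=O)CC(=O)c5c(O)cc(OCc6ccccc6)cc5O)cc4)c(OCc4ccccc4)cc3o2)cc1 | intermediate
18 | 5,7-bis(benzyloxy)-6-{4-[7-(benzyloxy)-5-hydroxy-4-oxo-4H-chromen-2-yl]phenoxy}-2-(4-methoxyphenyl)-4H-chromen-4-one | COc1ccc(-c2cc(=O)c3c(OCc4ccccc4)c(Oc4ccc(-c5cc(=O)c6c(O)cc(OCc7ccccc7)cc6o5)cc4)c(OCc4ccccc4)cc3o2)cc1 | intermediate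
19 | cryptomerin A, 5,7-dihydroxy-6-[4-(5,7-dihydroxy-4-oxo-4H-chromen-2-yl)phenoxy]-2-(4-methoxyphenyl)-4H-chromen-4-one | COc1ccc(-c2cc(=O)c3c(O)c(Oc4ccc(-c5cc(=O)c6c(O)cc(O)cc6o5)cc4)c(O)cc3o2)cc1 | target

## Step count and risk

Total: 13 steps. Longest linear sequence: 10 steps (steps 1, 2, 3, 4, 5, 9, 10, 11, 12, 13). The pyrone arm (steps 6, 7, 8) joins at step 10.

Step 11 (key step). Several processes could divert the opened chain:
- aldol closure onto the aryl ketone instead of Claisen closure onto the ester;
- retro-Claisen fragmentation of the triketone by the alkoxide;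
- re-lactonisation to the pyrone without cyclisation;
- alkoxide opening of the finished acacetin pyranone at higher temperature.

Fallback: the apigenin half is built by the classical chalcone route, setting out from phenol 7 and acetophenone 2 and coming back at 19. Phenol 7 and 4-fluorobenzaldehyde (K2CO3, DMF, 90 °C) should give the aldehyde 4-{[5,7-bis(benzyloxy)-2-(4-methoxyphenyl)-4-oxo-4H-chromen-6-yl]oxy}benzaldehyde F1. Claisen–Schmidt condensation of F1 with 2 (KOH, EtOH/THF, rt) should give the chalcone (E)-1-[2,4-bis(benzyloxy)-6-hydroxyphenyl]-3-(4-{[5,7-bis(benzyloxy)-2-(4-methoxyphenyl)-4-oxo-4H-chromen-6-yl]oxy}phenyl)prop-2-en-1-one F2. Oxidative cyclisation (I2 cat., DMSO, 120 °C) should give the tetrabenzyl biflavone 5,7-bis(benzyloxy)-6-{4-[5,7-bis(benzyloxy)-4-oxo-4H-chromen-2-yl]phenoxy}-2-(4-methoxyphenyl)-4H-chromen-4-one F3, and hydrogenolysis (H2, Pd/C) then gives 19. Partial loss of a peri benzyl group during the iodine step would be harmless.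

Step 10. C-acylation could be undercut in three ways:
- O-acylation of the silyl enol ether;
- protodesilylation of 14 by adventitious HCl, returning ketone 9;
- Lewis acid promoted acylation of the nucleophilic C3 of a second pyrone.

Fallback: the roles are reversed so that the precious half is a non-enolisable acyl donor; it sets out from 11 and 7 and comes back at 15. Lithiated 11 (LiN(SiMe3)2, THF, −78 °C) and N-methoxy-N-methylacetamide should give the ketone 4-(benzyloxy)-6-(2-oxopropyl)-2H-pyran-2-one F4. Phenol 7 and methyl 4-fluorobenzoate (K2CO3, DMSO, 120 °C) should give the ester methyl 4-{[5,7-bis(benzyloxy)-2-(4-methoxyphenyl)-4-oxo-4H-chromen-6-yl]oxy}benzoate F5. The dianion of F4 (LiN(i-Pr)2, 2 equiv per F4, THF, −78 °C, F4 in excess) is then aroylated at its terminal carbon by F5 (−78 to 0 °C), the known behaviour of β-dicarbonyl dianions, and acidic work-up gives 15.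

Step 2. The oxidation may stop at low conversion, the dibenzyl phenoxide may be poorly soluble in the aqueous base, and the hydroquinone may be over-oxidised. Fallback: Teuber oxidation followed by reduction, from 2 back to 4. Treatment of 2 with (KO3S)2NO (KH2PO4 buffer, aqueous acetone) should give the quinone 2-acetyl-3,5-bis(benzyloxy)cyclohexa-2,5-diene-1,4-dione F6, and Na2S2O4 in aqueous THF reduces it to 4.

Step 5. Substitution at a phenoxide flanked by two benzyloxy groups may be slow, and base-mediated self-condensation of 8 then consumes the electrophile. Fallback: copper-mediated oxidative O-arylation (Chan–Lam coupling) of 7 with 4-acetylphenylboronic acid (Cu(OAc)2, pyridine, 4 Å molecular sieves, CH2Cl2, air, rt), which sets out from 7 and returns directly to 9. It makes no compound outside the list (entered below as F0).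

## Further compounds

F1 | step 11 | 4-{[5,7-bis(benzyloxy)-2-(4-methoxyphenyl)-4-oxo-4H-chromen-6-yl]oxy}benzaldehyde | COc1ccc(-c2cc(=O)c3c(OCc4ccccc4)c(Oc4ccc(C=O)cc4)c(OCc4ccccc4)cc3o2)cc1
F2 | step 11 | (E)-1-[2,4-bis(benzyloxy)-6-hydroxyphenyl]-3-(4-{[5,7-bis(benzyloxy)-2-(4-methoxyphenyl)-4-oxo-4H-chromen-6-yl]oxy}phenyl)prop-2-en-1-one | COc1ccc(-c2cc(=O)c3c(OCc4ccccc4)c(Oc4ccc(/C=C/C(=O)c5c(O)cc(OCc6ccccc6)cc5OCc5ccccc5)cc4)c(OCc4ccccc4)cc3o2)cc1
F3 | step 11 | 5,7-bis(benzyloxy)-6-{4-[5,7-bis(benzyloxy)-4-oxo-4H-chromen-2-yl]phenoxy}-2-(4-methoxyphenyl)-4H-chromen-4-one | COc1ccc(-c2cc(=O)c3c(OCc4ccccc4)c(Oc4ccc(-c5cc(=O)c6c(OCc7ccccc7)cc(OCc7ccccc7)cc6o5)cc4)c(OCc4ccccc4)cc3o2)cc1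
F4 | step 10 | 4-(benzyloxy)-6-(2-oxopropyl)-2H-pyran-2-one | CC(=O)Cc1cc(OCc2ccccc2)cc(=O)o1
F5 | step 10 | methyl 4-{[5,7-bis(benzyloxy)-2-(4-methoxyphenyl)-4-oxo-4H-chromen-6-yl]oxy}benzoate | COC(=O)c1ccc(Oc2c(OCc3ccccc3)cc3oc(-c4ccc(OC)cc4)cc(=O)c3c2OCc2ccccc2)cc1
F6 | step 2 | 2-acetyl-3,5-bis(benzyloxy)cyclohexa-2,5-diene-1,4-dione | CC(=O)C1=C(OCc2ccccc2)C(=O)C(OCc2ccccc2)=CC1=O
F0 | step 5 | none | none
A1 | alternative 1 | methyl coumalate (methyl 2-oxo-2H-pyran-5-carboxylate) | COC(=O)c1ccc(=O)oc1
A2 | alternative 1 | [3,5-bis(benzyloxy)-4-(ethynyloxy)phenoxy]triisopropylsilane | C#COc1c(OCc2ccccc2)cc(O[Si](C(C)C)(C(C)C)C(C)C)cc1OCc1ccccc1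
A3 | alternative 1 | methyl 4-[2,6-bis(benzyloxy)-4-(triisopropylsilyloxy)phenoxy]benzoate | COC(=O)c1ccc(Oc2c(OCc3ccccc3)cc(O[Si](C(C)C)(C(C)C)C(C)C)cc2OCc2ccccc2)cc1
A4 | alternative 2 | 2-(4-methoxyphenyl)-6-methyl-4H-pyran-4-one | COc1ccc(-c2cc(=O)cc(C)o2)cc1
A5 | alternative 2 | 2-{4-[5,7-bis(benzyloxy)-4-oxo-4H-chromen-2-yl]phenoxy}propanedioyl dichloride | ClC(=O)C(Oc1ccc(-c2cc(=O)c3c(OCc4ccccc4)cc(OCc4ccccc4)cc3o2)cc1)C(Cl)=O
A6 | alternative 2 | 6-{4-[5,7-bis(benzyloxy)-4-oxo-4H-chromen-2-yl]phenoxy}-5,7-dihydroxy-2-(4-methoxyphenyl)-4H-chromen-4-one | COc1ccc(-c2cc(=O)c3c(O)c(Oc4ccc(-c5cc(=O)c6c(OCc7ccccc7)cc(OCc7ccccc7)cc6o5)cc4)c(O)cc3o2)cc1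
A7 | alternative 3 | 2-acetyl-3,5-bis(benzyloxy)phenyl 4-[3-acetyl-2,6-bis(benzyloxy)-4-(4-methoxybenzoyloxy)phenoxy]benzoate | COc1ccc(C(=O)Oc2cc(OCc3ccccc3)c(Oc3ccc(C(=O)Oc4cc(OCc5ccccc5)cc(OCc5ccccc5)c4C(C)=O)cc3)c(OCc3ccccc3)c2C(C)=O)cc1
A8 | alternative 3 | 1-[2,4-bis(benzyloxy)-6-hydroxyphenyl]-3-(4-{2,6-bis(benzyloxy)-4-hydroxy-3-[3-(4-methoxyphenyl)-3-oxopropanoyl]phenoxy}phenyl)propane-1,3-dione | COc1ccc(C(=O)CC(=O)c2c(O)cc(OCc3ccccc3)c(Oc3ccc(C(=O)CC(=O)c4c(O)cc(OCc5ccccc5)cc4OCc4ccccc4)cc3)c2OCc2ccccc2)cc1
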